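The cyclohexane ring is cut into two three-carbon pieces: C1–C2–C3 (C1 bears OH and CO2H; used as an α-keto ester that is also a 1-oxadiene) and C4–C5–C6 (a silyloxyacetone enol ether). The features exploited are the cis C3/C4 diol and the C1 carbinol β to C5, a hidden 1,5-diketone. In one pot, a Cu–bis(oxazoline)-catalysed inverse-demand hetero-Diels–Alder reaction joins C3 to C4 with both oxygens cis, and acid then converts the dihydropyran into the carbocycle by ring opening and aldol closure of C6 onto C1. Each piece brings one differently protected oxygen, so the caffeoyl and p-coumaroyl sites arrive differentiated.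

Key step: step 3

Remark: ring atoms carry quinic acid numbers (C1: C(OH)CO2H; C2, C6: CH2; C3: O-caffeoyl; C4: O-p-coumaroyl; C5: free secondary OH, cis to the carboxyl). The face shielded by the Cu catalyst is assigned from the square-planar chelate model (the (S,S)-ligand leaves the Si face of a bound 2-keto ester open), so the (R,R)-ligand is specified. Compounds 1, 2, 4, 12 and 17, both ligand enantiomers and Cu(OTf)2 are commercial.

Step 1
Reactants: 1 benzyl vinyl ether; 2 methyl chlorooxoacetate
Product: 3 methyl (E)-4-(benzyloxy)-2-oxobut-3-enoate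
Conditions: pyridine (1.2 equiv), CH2Cl2, 0 °C → rt
Reagents that add atoms: none
Why: C-acylation of the enol ether at its β-carbon by the oxalyl chloride and pyridine-mediated loss of HCl (vinylogous ester formation) give the conjugated alkoxy enone as the favoured E isomer.

Step 2
Reactants: 4 1-[(tert-butyldimethylsilyl)oxy]propan-2-one
Product: 5 (Z)-1-[(tert-butyldimethylsilyl)oxy]-2-[(trimethylsilyl)oxy]prop-1-ene
Conditions: TMSOTf (1.2 equiv), Et3N (1.5 equiv), CH2Cl2, 0 °C
Reagents that add atoms: trimethylsilyl trifluoromethanesulfonate, C[Si](C)(C)OS(=O)(=O)C(F)(F)F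
Why: Soft enolisation with silyl triflate and amine (silyl enol ether formation under equilibrating conditions) should give the more substituted enol ether on the oxygen-bearing carbon, with the two oxygens cis (Z).

Step 3
Reactants: 3 methyl (E)-4-(benzyloxy)-2-oxobut-3-enoate; 5 (Z)-1-[(tert-butyldimethylsilyl)oxy]-2-[(trimethylsilyl)oxy]prop-1-ene
Product: 8 methyl (1S,3R,4R)-3-(benzyloxy)-4-[(tert-butyldimethylsilyl)oxy]-1-hydroxy-5-oxocyclohexane-1-carboxylate, via dihydropyran cycloadduct 6 (not isolated), via open-chain diketo ester 7 (not isolated)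
Conditions: Cu(OTf)2 (10 mol %), (R,R)-t-Bu-box (11 mol %), 3 Å MS, Et2O, −40 °C; then 1 M aq HCl/THF, 0 °C; then extract, p-TsOH (10 mol %), CH2Cl2, 0 °C → rt
Reagents that add atoms: none
Why: The Cu(II)–bis(oxazoline) complex binds the 1,2-dicarbonyl unit of 3 and the electron-rich enediol ether 5 adds to the O=C1–C2=C3 oxadiene in an endo inverse-electron-demand hetero-Diels–Alder reaction ([4+2] closure of dihydropyran 6: C4 to C3, the silyloxy carbon C5 to the ketone oxygen). Aqueous acid cleaves the trimethylsilyl ketal, the hemiketal opens to the 2,6-diketo ester 7, and under anhydrous acid the methyl-ketone enol (C6) adds to the activated α-keto ester carbon C1 in a 6-(enolendo)-exo-trig aldol that closes the carbocycle, the pyranose-to-cyclohexanone change used by dehydroquinate synthase. The closest known reaction types are the Cu–box-catalysed cycloadditions of γ-alkoxy-β,γ-unsaturated α-keto esters with oxygenated enol ethers and the acid-catalysed cyclisation of 1,5-diketones. C3 and C4 are set in the cycloaddition: the (R,R)-ligand shields the Si face of the chelated ketone so that 5 adds to the Re face (C3 R), and the endo transition state of the (Z)-alkene places the C3 and C4 oxygens cis. C1 is set in the aldol by the substrate: in the hydrogen-bonded chair transition state the forming C1–O bond is axial and the ester equatorial, the bulky C4 silyloxy group is equatorial, so the cis C3 benzyloxy group is axial and accepts a hydrogen bond from the protonated ketone, which should put the C1 hydroxyl cis to the C3 oxygen. The regioselectivity of the cycloaddition follows from the methyl- and silyloxy-stabilised positive charge at C5, only the C6 enol can close a six-membered ring, and the acidic, amine-free conditions avoid β-elimination of the C3 benzyloxy group from 7.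

Step 4
Reactants: 8 methyl (1S,3R,4R)-3-(benzyloxy)-4-[(tert-butyldimethylsilyl)oxy]-1-hydroxy-5-oxocyclohexane-1-carboxylate
Product: 10 (1S,3R,4R,5R)-3-(benzyloxy)-4-[(tert-butyldimethylsilyl)oxy]-1-hydroxy-6-oxabicyclo[3.2.1]octan-7-one (3-O-benzyl-4-O-TBS-1,5-quinide), via diol ester 9 (not isolated)
Conditions: Me4NBH(OAc)3 (5 equiv), MeCN/AcOH 1:1, −30 → −20 °C; aqueous work-up; crude, PPTS (20 mol %), 5 Å MS, toluene, 90 °C
Reagents that add atoms: none
Why: Hydroxyl-directed 1,3-anti reduction (Evans–Saksena): the C1 hydroxyl exchanges onto boron and delivers hydride to the same face of the C5 ketone, so the new C5 hydroxyl is trans to the C1 hydroxyl and cis to the ester, and acid-catalysed transesterification then closes the γ-lactone that only this cis pair can form.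

Step 5
Reactants: 10 3-O-benzyl-4-O-TBS-1,5-quinide
Product: 11 (1S,3R,4R,5R)-4-[(tert-butyldimethylsilyl)oxy]-1,3-dihydroxy-6-oxabicyclo[3.2.1]octan-7-one (4-O-TBS-1,5-quinide)
Conditions: H2 (1 atm), 10 % Pd/C, EtOAc, rt
Reagents that add atoms: none
Why: Catalytic hydrogenolysis of the benzyl ether, placed before any cinnamate C=C is present, leaves the silyl ether, the lactone and all stereocentres untouched.

Step 6
Reactants: 12 caffeic acid
Product: 13 (E)-3-(3,4-diacetoxyphenyl)acrylic acid
Conditions: Ac2O, pyridine, rt; then H2O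
Reagents that add atoms: acetic anhydride, CC(=O)OC(C)=O
Why: O-acetylation of both phenols protects the catechol, and the mixed anhydride formed at the carboxyl is hydrolysed on aqueous work-up.

Step 7
Reactants: 13 (E)-3-(3,4-diacetoxyphenyl)acrylic acid; 11 4-O-TBS-1,5-quinide
Product: 15 (1R,3R,4R,5R)-4-[(tert-butyldimethylsilyl)oxy]-1-hydroxy-7-oxo-6-oxabicyclo[3.2.1]octan-3-yl (E)-3-(3,4-diacetoxyphenyl)acrylate, via diacetylcaffeoyl chloride 14 (not isolated)
Conditions: (COCl)2, DMF (cat.), CH2Cl2, 0 °C → rt, concentrate; then 11, pyridine, DMAP (10 mol %), CH2Cl2, 0 °C → rt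
Reagents that add atoms: oxalyl chloride, O=C(Cl)C(=O)Cl (chlorine of 14)
Why: Acid chloride formation (Vilsmeier activation) and DMAP-catalysed esterification of the only secondary hydroxyl of 11, the equatorial 3-OH, while the tertiary 1-OH should not react at this temperature.

Step 8
Reactants: 15 3-O-(diacetylcaffeoyl)-4-O-TBS-1,5-quinide
Product: 16 (1R,3R,4R,5R)-1,4-dihydroxy-7-oxo-6-oxabicyclo[3.2.1]octan-3-yl (E)-3-(3,4-diacetoxyphenyl)acrylate
Conditions: HF·pyridine, pyridine/THF, 0 °C → rt
Reagents that add atoms: none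
Why: Fluoride cleavage of the silyl ether under buffered acidic conditions that should keep aryl acetates, cinnamate and lactone intact and disfavour migration of the equatorial 3-O-acyl group to the axial 4-OH.

Step 9
Reactants: 17 p-coumaric acid
Product: 18 (E)-3-(4-acetoxyphenyl)acrylic acid
Conditions: Ac2O, pyridine, rt; then H2O
Reagents that add atoms: acetic anhydride, CC(=O)OC(C)=O
Why: O-acetylation of the phenol as in step 6.

Step 10
Reactants: 18 (E)-3-(4-acetoxyphenyl)acrylic acid; 16 3-O-(diacetylcaffeoyl)-1,5-quinide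
Product: 20 (1R,3R,4R,5R)-4-{[(E)-3-(4-acetoxyphenyl)acryloyl]oxy}-1-hydroxy-7-oxo-6-oxabicyclo[3.2.1]octan-3-yl (E)-3-(3,4-diacetoxyphenyl)acrylate, via 4-acetoxycinnamoyl chloride 19 (not isolated)
Conditions: (COCl)2, DMF (cat.), CH2Cl2, 0 °C → rt, concentrate; then 16, pyridine, DMAP (20 mol %), CH2Cl2, rt → 40 °C
Reagents that add atoms: oxalyl chloride, O=C(Cl)C(=O)Cl (chlorine of 19)
Why: Acid chloride formation and DMAP-catalysed esterification of the axial 4-hydroxyl, the only remaining secondary alcohol, which the tertiary 1-OH cannot match in rate.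

Step 11
Reactants: 20 fully protected diester lactone
Product: 21 (1R,3R,4S,5R)-3-{[(E)-3-(3,4-dihydroxyphenyl)acryloyl]oxy}-1,5-dihydroxy-4-{[(E)-3-(4-hydroxyphenyl)acryloyl]oxy}cyclohexane-1-carboxylic acid (3-O-caffeoyl-4-O-p-coumaroylquinic acid)
Conditions: 2 M aq HCl/THF 1:3, rt, several days
Reagents that add atoms: water, O
Why: Acid-catalysed hydrolysis should cleave the three aryl acetates and open the strained bicyclic γ-lactone, while the two cinnamoyl esters of secondary alcohols hydrolyse far more slowly and acid suppresses acyl migration.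

Compound list
1 | benzyl vinyl ether | C=COCc1ccccc1 | starting material
2 | methyl chlorooxoacetate | COC(=O)C(=O)Cl | starting material
3 | methyl (E)-4-(benzyloxy)-2-oxobut-3-enoate | COC(=O)C(=O)/C=C/OCc1ccccc1 | intermediate
4 | 1-[(tert-butyldimethylsilyl)oxy]propan-2-one | CC(=O)CO[Si](C)(C)C(C)(C)C | starting material
5 | (Z)-1-[(tert-butyldimethylsilyl)oxy]-2-[(trimethylsilyl)oxy]prop-1-ene | C/C(O[Si](C)(C)C)=C/O[Si](C)(C)C(C)(C)C | intermediate
6 | methyl (2R,3R,4R)-4-(benzyloxy)-3-[(tert-butyldimethylsilyl)oxy]-2-methyl-2-[(trimethylsilyl)oxy]-3,4-dihydro-2H-pyran-6-carboxylate (three oxygens cis) | COC(=O)C1=C[C@@H](OCc2ccccc2)[C@@H](O[Si](C)(C)C(C)(C)C)[C@@](C)(O[Si](C)(C)C)O1 | intermediate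
7 | methyl (4R,5R)-4-(benzyloxy)-5-[(tert-butyldimethylsilyl)oxy]-2,6-dioxoheptanoate | COC(=O)C(=O)C[C@@H](OCc1ccccc1)[C@@H](O[Si](C)(C)C(C)(C)C)C(C)=O | intermediate
8 | methyl (1S,3R,4R)-3-(benzyloxy)-4-[(tert-butyldimethylsilyl)oxy]-1-hydroxy-5-oxocyclohexane-1-carboxylate | CC(C)(C)[Si](C)(C)O[C@H]1C(=O)C[C@](O)(C(=O)OC)C[C@H]1OCc1ccccc1 | intermediate
9 | methyl (1R,3R,4S,5R)-3-(benzyloxy)-4-[(tert-butyldimethylsilyl)oxy]-1,5-dihydroxycyclohexane-1-carboxylate | CC(C)(C)[Si](C)(C)O[C@H]1[C@H](O)C[C@](O)(C(=O)OC)C[C@H]1OCc1ccccc1 | intermediate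
10 | (1S,3R,4R,5R)-3-(benzyloxy)-4-[(tert-butyldimethylsilyl)oxy]-1-hydroxy-6-oxabicyclo[3.2.1]octan-7-one | CC(C)(C)[Si](C)(C)O[C@H]1[C@H]2C[C@](O)(C(=O)O2)C[C@H]1OCc1ccccc1 | intermediate
11 | (1S,3R,4R,5R)-4-[(tert-butyldimethylsilyl)oxy]-1,3-dihydroxy-6-oxabicyclo[3.2.1]octan-7-one | CC(C)(C)[Si](C)(C)O[C@H]1[C@H]2C[C@](O)(C(=O)O2)C[C@H]1O | intermediate
12 | caffeic acid | O=C(O)/C=C/c1ccc(O)c(O)c1 | starting material
13 | (E)-3-(3,4-diacetoxyphenyl)acrylic acid | CC(=O)Oc1ccc(/C=C/C(=O)O)cc1OC(C)=O | intermediate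
14 | (E)-3-(3,4-diacetoxyphenyl)acryloyl chloride | CC(=O)Oc1ccc(/C=C/C(=O)Cl)cc1OC(C)=O | intermediate
15 | (1R,3R,4R,5R)-4-[(tert-butyldimethylsilyl)oxy]-1-hydroxy-7-oxo-6-oxabicyclo[3.2.1]octan-3-yl (E)-3-(3,4-diacetoxyphenyl)acrylate | CC(C)(C)[Si](C)(C)O[C@H]1[C@H]2C[C@](O)(C(=O)O2)C[C@H]1OC(=O)/C=C/c1ccc(OC(C)=O)c(OC(C)=O)c1 | intermediate
16 | (1R,3R,4R,5R)-1,4-dihydroxy-7-oxo-6-oxabicyclo[3.2.1]octan-3-yl (E)-3-(3,4-diacetoxyphenyl)acrylate | O[C@H]1[C@H]2C[C@](O)(C(=O)O2)C[C@H]1OC(=O)/C=C/c1ccc(OC(C)=O)c(OC(C)=O)c1 | intermediate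
17 | p-coumaric acid | O=C(O)/C=C/c1ccc(O)cc1 | starting material
18 | (E)-3-(4-acetoxyphenyl)acrylic acid | CC(=O)Oc1ccc(/C=C/C(=O)O)cc1 | intermediate
19 | (E)-3-(4-acetoxyphenyl)acryloyl chloride | CC(=O)Oc1ccc(/C=C/C(=O)Cl)cc1 | intermediate
20 | (1R,3R,4R,5R)-4-{[(E)-3-(4-acetoxyphenyl)acryloyl]oxy}-1-hydroxy-7-oxo-6-oxabicyclo[3.2.1]octan-3-yl (E)-3-(3,4-diacetoxyphenyl)acrylate | CC(=O)Oc1ccc(/C=C/C(=O)O[C@H]2[C@H]3C[C@](O)(C(=O)O3)C[C@H]2OC(=O)/C=C/c2ccc(OC(C)=O)c(OC(C)=O)c2)cc1 | intermediate
21 | 3-O-caffeoyl-4-O-p-coumaroylquinic acid, (1R,3R,4S,5R) | O=C(/C=C/c1ccc(O)cc1)O[C@H]1[C@H](O)C[C@](O)(C(=O)O)C[C@H]1OC(=O)/C=C/c1ccc(O)c(O)c1 | target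

Total step count: 11. Longest linear sequence: 8 steps (step 1 or 2, then 3, 4, 5, 7, 8, 10, 11).

Steps most likely to fail

Step 3. The ring closure may go through the other chair and place the C1 hydroxyl trans to the C3 oxygen, benzyl alcohol may be lost from 7 by β-elimination, or endo and regiocontrol may erode in the cycloaddition. The fallback sets out from 3 and ketone 4 (without making 5) and comes back at 8. It is an amine-catalysed domino Michael/aldol reaction (9-amino-9-deoxy-epi-cinchona alkaloid trifluoroacetate, toluene, rt). The enamine of 4 on its oxygen-bearing carbon should add to C3 of 3, and a second enamine on the methyl side should then close onto the keto ester, with the catalyst enantiomer chosen to match. Both bonds are still made in one operation, by enamine instead of Lewis-acid activation. It passes through 7 again and makes no compound outside the list (none F0).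

Step 4. Hydride delivery from the hindered tertiary C1 hydroxyl may be slow, so that undirected reduction gives the C5 epimer, which cannot lactonise. The fallback sets out from 8 and comes back at 10, and sets C5 by inversion. L-Selectride (THF, −78 °C) should attack opposite the axial C1 and C3 oxygens and give methyl (1R,3R,4S,5S)-3-(benzyloxy)-4-[(tert-butyldimethylsilyl)oxy]-1,5-dihydroxycyclohexane-1-carboxylate F1. LiOH (THF/H2O) then gives (1R,3R,4S,5S)-3-(benzyloxy)-4-[(tert-butyldimethylsilyl)oxy]-1,5-dihydroxycyclohexane-1-carboxylic acid F2. Intramolecular Mitsunobu lactonisation (PPh3, DIAD, THF) should displace the activated C5 oxygen by the carboxylate with inversion and give 10.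

Step 11. During the long acidic hydrolysis the cinnamoyl esters may be partly cleaved or migrate, or the lactone may open incompletely. The fallback sets out from 20 and comes back at 21, in two chemoselective operations. NH4OAc in aqueous methanol (rt) should transesterify only the three aryl acetates and give 3-O-caffeoyl-4-O-p-coumaroyl-1,5-quinide F3. The lactone is then opened on its own with dilute aqueous trifluoroacetic acid (THF/H2O, rt).

Further compounds
F0 | step 3 | none | none
F1 | step 4 | methyl (1R,3R,4S,5S)-3-(benzyloxy)-4-[(tert-butyldimethylsilyl)oxy]-1,5-dihydroxycyclohexane-1-carboxylate | CC(C)(C)[Si](C)(C)O[C@H]1[C@@H](O)C[C@](O)(C(=O)OC)C[C@H]1OCc1ccccc1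
F2 | step 4 | (1R,3R,4S,5S)-3-(benzyloxy)-4-[(tert-butyldimethylsilyl)oxy]-1,5-dihydroxycyclohexane-1-carboxylic acid | CC(C)(C)[Si](C)(C)O[C@H]1[C@@H](O)C[C@](O)(C(=O)O)C[C@H]1OCc1ccccc1
F3 | step 11 | 3-O-caffeoyl-4-O-p-coumaroyl-1,5-quinide | O=C(/C=C/c1ccc(O)cc1)O[C@H]1[C@H]2C[C@](O)(C(=O)O2)C[C@H]1OC(=O)/C=C/c1ccc(O)c(O)c1
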